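**Minutes on the next flask**

The analyst opened from the dawn run, whose target read 67.8 % at 6.00 h, while the summer run, with more nucleophile, read 79.4 % at 6.00 h.

| setting | dawn | summer | flask |
|---|---|---|---|
| electrophile | 0.10 M | 0.10 M | 0.10 M |
| nucleophile | 2.8 equiv | 4.4 equiv | 2.00 equiv |
| free base | 0.80 equiv | 0.80 equiv | 0.800 equiv |
| remark | run made earlier | run made earlier |  |
| time |  |  | 10 h |

| run | time / h | electrophile / % | target / % |
|---|---|---|---|
| dawn | 0.417 | 62.1 | 26.7 |
| dawn | 1.33 | 25.9 | 50.8 |
| dawn | 2.00 | 14.1 | 59.2 |
| dawn | 3.00 | 6.4 | 64.9 |
| dawn | 5.00 | 1.9 | 67.7 |
| dawn | 6.00 | 1.9 | 67.8 |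
| summer | 1.00 | 22.3 | 59.5 |
| summer | 2.00 | 6.6 | 74.8 |
| summer | 3.00 | 2.6 | 78.1 |
| summer | 4.00 | 1.0 | 79.3 |
| summer | 5.00 | 0.2 | 79.2 |
| summer | 6.00 | 0.2 | 79.4 |

(scatter of a reading: 1 percentage point)

- part of the electrophile that has reacted at 10 h
- share of the unused nucleophile that is free and not bound as protonated nucleophile, at 10 h

- the earlier runs were read with a standard deviation of 1 percentage point
- what has gone from electrophile into another species counts as reacted, even if it can come back
- the earlier runs do not show how much of nucleophile is bound; that part of a forecast is a guess

She proposed to carry one reading, the split σ, a selectivity factor: target over the rest of the charged electrophile, divided by the equivalents of nucleophile charged. Dawn reads σ = 0.752 per equivalent and summer reads 0.876, a gap that she left open. She took the dawn value, since that run's charge lies nearer the flask's.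

On this reckoning, which was her own, the flask's ratio is ρ = σ × equivalents = 1.50, so target stands near 60.1 % of the charge.

The forecaster tabled 99 % reacted, within 96.5 % to 100 %, and 90 % of the unused nucleophile free, within 70 % to 100 %. The forecaster's own target figure was about 58 %, and of the free share the forecaster said: “This is a guess”.

The flask gave 99.0 % reacted and 74.7 % free, the second 15 percentage points under the forecast but inside its range.

    electrophile ⇌ dormant form (K = 21.0, k = 0.320 /h)
    nucleophile + acid set free ⇌ protonated nucleophile, settled at all times (K = 14000 /M)
    electrophile + acid set free ⇌ idle adduct, settled at all times (K = 3.10 /M)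
    electrophile + nucleophile → acid set free + target (k = 3.00 /M/h)
    2 free base → self-condensation product (k = 20.0 /M/h)
    acid set free + free base ⇌ salt of the base, settled at all times (K = 4.00 × 10⁵ /M)

In the flask, the rate of electrophile use by the target step over the forward rate alone into the dormant form is 1.9 just after the start and 0.97 at 10.0 h; ρ lies below the first and above the second. At that hour the flask holds 61.3 % target against 37.7 % dormant form. With 0.800 equiv of nucleophile, σ gives 37.6 % target, and that neighbour flask holds 35.2 %.

Readings and results are simulated with constants of no real substance; scatter was added.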